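**The flasks.** The enzyme in these flasks turns substrate into target, and I want the quantity that sets its pace.

all flasks: free enzyme 6.7 µM
- south-east: substrate 0.067 M; impurity 0.80 µM; temperature −10 °C; run made earlier
- west: substrate 0.067 M; impurity 3.2 µM; temperature 20 °C; run made earlier
- north: substrate 0.034 M; impurity 1.6 µM; temperature −10 °C; run made earlier
- oak: substrate 0.067 M; impurity 1.6 µM; temperature −5 °C; time 5.0 d
- birch: substrate 0.067 M; impurity 1.6 µM; temperature 20 °C; time 5.0 d
- larch: substrate 0.067 M; impurity 1.6 µM; temperature 45 °C; time 5.0 d

- south-east (time / d: target / %, substrate / %): 0.417: 1.3, 99.5; 1.25: 3.6, 99.0; 2.50: 3.9, 95.9; 4.00: 5.4, 93.9; 5.00: 7.2, 92.1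
- west (time / h: target / %, substrate / %): 3.00: 3.4, 90.5; 8.00: 7.6, 79.7; 20.0: 15.7, 56.0; 30.0: 19.7, 42.1; 40.0: 21.8, 32.4
- north (time / d: target / %, substrate / %): 1.04: 2.4, 97.3; 2.08: 4.9, 94.8; 3.00: 6.4, 93.1; 4.00: 8.1, 90.9; 5.00: 9.8, 88.8

(scatter of a reading: 0.5 percentage points)



- which flask leads in amount of target, in percent of the substrate charged ("all alike" within 1.5 percentage points) (oak / birch / larch / all alike)
- how much target is there at the end, in percent of the substrate charged: oak
- how much target is there at the end, in percent of the substrate charged: birch
- how much target is there at the end, in percent of the substrate charged: larch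

**Order first.** I count each impurity as taking one free enzyme out of work, so the working enzyme is c(free enzyme) minus c(impurity). The south-east run then gives 164 /d for the turnover frequency, the target made per working enzyme per day. The north run, with half the substrate, gives 131 /d. So the order in substrate reads 0.331, well below one, and I let c(working enzyme) carry the rate.

**Two ways.** The turnover can also be read from the substrate lost. In the south-east run that gives 179 /d. The two readings behind it differ by 0.7 percentage points against a scatter of 0.5 points each, so I trust the number. In the west run at 8.00 h the target way gives 4360 /d and the substrate way 11700 /d. They part: 13 points of substrate has left without appearing as target. The substrate way therefore counts a second exit, and I keep the target way.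

**My reckoning.** The two target turnovers give an apparent activation energy of 70.2 kJ/mol. At −5 °C I reckon a turnover of 297 /d, and a straight line over 5.0 d puts oak at 11.3%. I draw no such line for birch or larch, since the west target gains 2.1 points between its last two readings.

**The forecast.** It names birch as leader, with oak 13.5%, birch 25% and larch 2%, and it reads the west run this way: “The falling target/loss ratio in west suggests target slowly decays”.

**The result.** The leader is birch, with oak 11.1%, birch 17.7% and larch 6.15%. The forecast's birch stands 7.3 points too high.

    substrate + free enzyme ⇌ complex (K = 18.0 /M, k = 640 /M/s, Ea = 38.0 kJ/mol, ΔH = −34.0 kJ/mol)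
    complex ⇌ free enzyme + target (K = 0.0560 M, k = 0.0960 /s, Ea = 82.0 kJ/mol, ΔH = −3.00 kJ/mol)
    free enzyme → unfolded enzyme (k = 2.80 × 10⁻⁷ /s, Ea = 205 kJ/mol)
    substrate → uncatalysed product (k = 5.20 × 10⁻⁶ /s, Ea = 109 kJ/mol)
    free enzyme + impurity → spent catalyst (k = 150 /M/s, Ea = 39.0 kJ/mol)
    (constants at 20 °C)

**Oak explained.** Read back, oak's target gives a turnover of 291 /d against my 297 /d. At the end oak holds spent catalyst 23.9% of the catalyst and impurity 0% of its charge. Two things act together on oak's target: the time given, since after 50.0 d oak holds 64.1%, and the return of complex to substrate and free enzyme, with which struck out oak holds 17.9% instead of 11.1%.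

**Colder neighbour.** Take oak's charge at −20 °C. Scaling 164 /d with the same energy gives 1.75% of target. The computed flask holds 1.58%.

(The earlier runs and the new flask were generated by integration from invented constants; scatter was added.)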